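69.3% of the product reads as L at 4.00 h, Tuesday's and Monday's runs pooled. I call this the L share, L over L and J together, and I carry it to the new flask.

the same everywhere: E 0.63 M; Q 0.63 M

| run | X | D | remark | time |
|---|---|---|---|---|
| Tuesday's | 2.2 equiv | 0.34 mol% | run made earlier |  |
| Monday's | 2.2 equiv | 0.77 mol% | run made earlier |  |
| flask | 2.20 equiv | 0.51 mol% |  | 5.0 h |

* L and J together, in percent of the E and Q charged together, at 5.0 h
* excess of L over J in the product at 5.0 h
* whether the exchange between E and Q keeps pace with the reaction: how far the product's excess at 5.0 h gets from its value without exchange to its value with instant exchange (above 80% keeps pace, below 20% hardly takes part, else lags behind)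

- X is single-handed; E and Q are mirror images of each other, charged as a racemate, each of them at the stated concentration
- what was read earlier has a scatter of 0.5 percentage points, one standard deviation
- an excess is the difference of the two amounts in percent of their sum
- an excess is below zero if the other one leads
- the handed part of X does not stay in what it makes, so the products of the two hands are mirror images too

- Tuesday's (time / h: L / %, J / %): 0.833: 7.8, 2.9; 1.50: 12.1, 4.3; 2.50: 17.6, 7.1; 3.00: 19.8, 8.1; 4.00: 22.9, 9.7
- Monday's (time / h: L / %, J / %): 0.833: 8.0, 2.9; 1.50: 12.8, 5.1; 2.50: 16.6, 6.4; 3.00: 19.1, 8.1; 4.00: 23.5, 10.9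

(readings scatter by 0.5 percentage points)

I read the two tables row against row. All three flasks start with c(E) at 0.63 M, and c(Q) the same. Monday's run has 0.77 mol% of D and Tuesday's 0.34 mol%, yet their L at 4.00 h reads 23.5% and 22.9%.

Pooled, the first row gives an L share of 73.1%, which is higher than the last row's by 3.8 percentage points. A falling share is what separate pools of E and Q give, a composition drift; a flat share is what instant exchange gives. But the first row rests on J of 2.9% and 2.9%, smaller than the last row's 9.7% and 10.9%, each with a scatter of 0.5 points. So I trust the last row and freeze its share. That gives an excess of L over J of 38.5%. I leave the pace open, since these rows do not separate the two pictures.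

The forecast gives 38.1% for y, 38.4% for the excess, and "hardly takes part", on this ground: “The run with more D shows no higher excess, so exchange is negligible.” Its excess lies close to mine, but it lets the excess fall with conversion, while I hold the share flat.

The flask gives 38.4% for y, 39.8% for the excess, and "keeps pace", 97% of the way to the excess with instant exchange: a dynamic kinetic resolution.

    X + D → G (k = 9.00 × 10⁻⁴ M⁻¹ min⁻¹)
    X ⇌ Z (K = 0.440, k = 0.00600 min⁻¹)
    X + E → L (k = 0.00280 M⁻¹ min⁻¹)
    E + D ⇌ Q + D, rate k4*[D]*[E] forward; the back reaction follows from the equilibrium constant (k = 47.0 M⁻¹ min⁻¹)
    X + Q → J (k = 0.00120 M⁻¹ min⁻¹)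

The excess stands at 39.8% after 0.500 h and 39.8% after 2.50 h, while Q leads E by 0.201% at 5.00 h. The L share times y gives 26.6% for L here, and the flask holds 26.9%. In the neighbour flask with 3.70 equiv of X, y is 56.7%, so the share gives 39.3%, and that flask holds 39.6%.

The readings come from a simulation from invented constants, noise included.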